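Of all that had become target or isomer of the product by the last two readings of the north run, target was 80.5%. Call this pooled share s, the selectivity for target. An even split is the zero of its scale, and s lies 31 percentage points above it.

in all of them: starting material 0.50 M; impurity 3.6 mM

|  | free catalyst | temperature | remark | time |
|---|---|---|---|---|
| north-west | 3.4 mM | 10 °C | run made earlier |  |
| north | 7.5 mM | 28 °C | run made earlier |  |
| Wednesday's | 5.0 mM | 15 °C |  | 5.0 d |
| Friday's | 5.0 mM | 40 °C |  | 5.0 d |

north-west run (percent of the starting material charged)

| time / d | target / % | isomer of the product / % |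
|---|---|---|
| 0.333 | 0.2 | 0 |
| 0.833 | 0.9 | 0.1 |
| 1.67 | 0.5 | 0.2 |
| 4.00 | 1.2 | 0 |

north run (percent of the starting material charged)

| time / h | target / % | isomer of the product / % |
|---|---|---|
| 6.00 | 1.9 | 0 |
| 15.0 | 3.2 | 0 |
| 30.0 | 4.1 | 0.8 |
| 48.0 | 5.0 | 1.4 |

(readings scatter by 0.3 percentage points)

- the flask with the highest share of target in all that became target or isomer of the product ("all alike" if they lie within 1.5 percentage points) (Wednesday's / Friday's / all alike)
- share of target in all that became target or isomer of the product, Wednesday's
- share of target in all that became target or isomer of the product, Friday's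

- the numbers in the tables scatter by 0.3 percentage points (one standard deviation)
- in a conversion other conformer counts as not yet reacted
- a reading or a percentage of target counts all its forms, free or not

Two chemists read these runs. The first holds that target turns into isomer, so the share must fall with time. The forecast is hers: “it forms from target, in sequence”. The north isomer reads 0% at 15.0 h and then climbs. She expects 88% for Wednesday's and 28% for Friday's, and names Wednesday's.

I am the second. I hold that both products form side by side and answer alike to temperature, so the share stays near s. The north shares at 30.0 h and 48.0 h are 83.7% and 78.1%. That looks like a fall. But one standard deviation more on the earlier isomer reading takes the first share to 78.8%. So I see no fall I can trust. The zero at 15.0 h counts against me, because s asks for 0.774% of isomer there. I still commit to 80.5% for both flasks, which makes them all alike.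

The simulation gives 86.1% for Wednesday's and 81.0% for Friday's, so Wednesday's comes first, by more than the margin of 1.5 points.

    other conformer ⇌ dormant form (K = 2.95, k = 0.00379 h⁻¹, Ea = 104 kJ mol⁻¹, ΔH = −59.0 kJ mol⁻¹)
    free catalyst + target ⇌ idle complex, settled at all times (K = 89.1 L mol⁻¹, ΔH = −54.0 kJ mol⁻¹)
    starting material + free catalyst → free catalyst + target (k = 2.59 L mol⁻¹ h⁻¹, Ea = 78.0 kJ mol⁻¹)
    starting material ⇌ other conformer (K = 0.0985, k = 0.0473 h⁻¹, Ea = 95.0 kJ mol⁻¹, ΔH = −28.0 kJ mol⁻¹)
    free catalyst + impurity → spent catalyst (k = 104 L mol⁻¹ h⁻¹, Ea = 64.0 kJ mol⁻¹)
    free catalyst + other conformer → free catalyst + isomer of the product (k = 7.02 L mol⁻¹ h⁻¹, Ea = 77.0 kJ mol⁻¹)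
    (constants at 40 °C)

On Friday's, s lands 0.50 points below the flask and the forecast 53 points below it. On Wednesday's, the forecast is 1.9 points off and s 5.6 points off, and I lose the choice of flask. In the scheme, isomer comes from other conformer, not from target. A share falling with time, as she expected, does appear when Wednesday's is left until 50.0 d, where the share reaches 69.5%, while Friday's left as long stands at 79.7%. Now take Friday's repeated at 55 °C, with amounts and time held. The reckoning again says 80.5%. That flask holds 32.4% of target and 5.03% of isomer, a share of 86.5%.

All runs are simulated from invented constants, and the scatter is random.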